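## Structural features

The target is a monocyclic 1,2-dioxane (O1–O2–C3–C4–C5–C6) with a CH2CO2H arm on C3 and, on C6, a methoxy group and a sixteen-carbon chain, so C6 is a peroxyketal carbon. The chain is (CH2)3–C≡C–CH=CH–(CH2)7–CH=CH2, with an E enyne and a terminal alkene held three methylene groups away from the ring. The two stereocentres, C3 (S) and C6 (R), are not adjacent but 1,4-related through C4 and C5. Reading the SMILES places the methoxy group and the arm on the same ring face, so in the chair the arm and the long chain are equatorial and the methoxy group is axial. The fragile elements are the O–O bond (hydride, hydrogenation, stoichiometric phosphine, low-valent metals), the peroxyketal (exchange in protic acid), the C3–H/arm pair once a carbonyl sits β to the peroxide oxygen (base-induced β-elimination or Kornblum–DeLaMare cleavage), and the enyne and alkene. The real difficulty is a configurationally defined secondary C–O–O bond at C3, for which no general asymmetric peroxidation exists, together with the C6 configuration relative to it. The key step exploits the fact that C6, flanked by O1 and the methoxy oxygen, ionises reversibly to a ring peroxycarbenium ion while C3 is inert, so the anomeric preference at C6 and the equatorial preference of both carbon substituents make the wanted epimer the thermodynamic one. The open-chain form of the ring is a γ-hydroperoxy ketone (hydroperoxide on C9, carbonyl on C6 of an undec-1-yn-6-one); a δ relationship would close a seven-membered ring, so the γ locant is the correct one.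

## Logic of the disconnections

24 ⇒ 20 + 23. The C(sp)–C(sp2) bond between the alkyne and the E alkene of the side chain is cut. This keeps the diene and the enyne out of every peroxide-forming and acidic step and makes the route convergent. The forward coupling must tolerate the O–O bond and a free carboxylic acid and must keep the E geometry of the C–I partner.

23 ⇒ 22 ⇒ 21. The iodoalkene C=C bond is cut back to an aldehyde carbon (one-carbon homologation), and the aldehyde to the alcohol. The gain is a cheap ten-carbon alkenol. The demand is E selectivity in the olefination.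

20 ⇒ 18 ⇒ 17. The carboxyl group is traced to a primary alcohol and that to its silyl ether. The arm is carried at the alcohol level because a carbonyl β to the peroxide oxygen would not survive the basic peroxide alkylation. The forward oxidation must be non-basic and non-reducing.

17 ⇒ 15 (through 16). The bonds O1–C6 and C6–OMe are cut. This removes the ring and the C6 stereocentre and leaves an acyclic chain with one stereocentre. The forward step must run under equilibrium control so that C6 settles under the influence of C3.

15 ⇒ 14. No bond of the skeleton is cut; the hydroperoxide and the ketone are both put into ketal-type masks. The gain is that 15 never has to be isolated or stored and that 14 is stable to base. The demand is that one acid removes both masks in the flask of the key step. The alkyne is left uncapped: a trimethylsilyl cap would be open to attack by the peroxide anion in DMF, and the dianion used in step 5 makes a cap unnecessary.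

14 ⇒ 11 + 13, and 13 ⇒ 12. The C–O bond between the stereocentre and the peroxide is cut. This puts the configuration problem on a carbinol carbon, where it is easy to solve. The forward SN2 must go with clean inversion on a secondary sulfonate, without E2 and with the ketone masked (a free one would cyclise through its enolate and add the peroxide anion).

11 ⇒ 10 ⇒ 9. These are functional-group changes only: ketal back to ketone, sulfonate back to alcohol. The order is dictated by the fact that a free γ-hydroxyl would form the cyclic methyl ketal, so the sulfonate has to be in place before ketalization.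

9 ⇒ 7 + 5, and 7 ⇒ 6. The C7–C8 bond between the ketone α-carbon and the carbinol-bearing chain is cut. This splits the chain into two pieces of similar size and sets the 1,4 relationship of oxygen and carbonyl directly. The forward step needs metalation at the methyl side of the hydrazone and attack at the unsubstituted epoxide carbon; the stereocentre is only a spectator.

5 ⇒ 3 ⇒ 2 ⇒ 1. The epoxide C–O bond at the primary carbon is cut back to a 1,2-diol and that to the acetonide of the chiral pool. The stereocentre is bought, and no step breaks a bond to it before step 9.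

## Other disconnections considered

Alternative 1: The cut removes both C–O bonds of the peroxide at once (O1–C6 and O2–C3, a retro-[4+2]), after C4=C5 is introduced and the C6 ketal oxygen is tied back to the arm in a seven-membered dienol ether. The substrate would be (2R)-2-{[(tert-butyldimethylsilyl)oxy]methyl}-7-[5-(triisopropylsilyl)pent-4-yn-1-yl]-2,3-dihydrooxepine A1. Sensitised singlet oxygen would add across its diene termini to give (1R,3R,5R)-3-{[(tert-butyldimethylsilyl)oxy]methyl}-1-[5-(triisopropylsilyl)pent-4-yn-1-yl]-2,6,7-trioxabicyclo[3.2.2]non-8-ene A2.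
- In its favour: both C–O bonds come from O2 in one neutral, suprafacial step, and no peroxide nucleophile has to displace a secondary sulfonate. On that point the alternative is better than the chosen plan, whose step 9 is its weakest link. The tether also forces the ketal oxygen and the arm to be cis, and the stereocentre of A1 is excised later.
- Against it: A1 is an electron-rich cyclic dienol ether, so [2+2] addition at the enol ether and ene reaction at its allylic CH2 would compete with the [4+2] mode, and A1 is itself a multistep target.
- Face selectivity: in A2 as formulated the silyloxymethyl group lies on the same face of the seven-membered ring as the peroxide bridge. Oxygen would therefore have to add syn to the only control element; anti approach would call for the enantiomer of A1.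
- After the key step: C8=C9 of A2 must be reduced with diimide, the bridging ketal opened by methanol against the entropic preference for the bridge, and the arm cut down by glycol cleavage and oxidation.
- Comparison: on C6 the two plans are equal, because methanolysis passes through the same peroxycarbenium ion and the same thermodynamics decide. On C3 the chosen plan is more predictable (chiral-pool carbinol plus inversion against substrate-controlled face selectivity). On step economy the alternative is clearly longer.

Alternative 2: The cut is at C3–C4 and O1–C6. Methyl 3-methoxy-3-[(triethylsilyl)peroxy]propanoate A3 would be ionised by a chiral silylium imidodiphosphorimidate to a silylperoxy carbenium ion. A ring CH2 of [5-(1-methoxycyclopropyl)pent-1-yn-1-yl]trimethylsilane A4 would attack it, and the silylperoxy oxygen would close on the resulting C6 oxocarbenium ion. The product would be methyl 2-[(3S)-6-methoxy-6-[5-(trimethylsilyl)pent-4-yn-1-yl]-1,2-dioxan-3-yl]acetate A5 as both C6 epimers.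
- In its favour: it is the shortest and most convergent plan. The arm arrives at the carboxyl oxidation level without a protecting group, and C3 is set by a catalyst, so either enantiomer is accessible. On step and redox economy it is better than the chosen plan, and it also avoids the sulfonate displacement.
- Against it: a cyclopropyl ether as the three-carbon partner of a peroxycarbenium ion has no close analogy. The cation from A3 carries acidic hydrogens next to the ester and could lose a proton to a β-peroxy acrylate. Face control of a small, flexible aliphatic cation by a counter-anion is unproven, and the later ester hydrolysis puts a base next to a β-peroxy ester.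
- Comparison: on C6 the plans are equal, since the epimers of A5 would be equilibrated by the same acid in methanol. On C3 the chosen plan is more secure, because its enantiopurity is inherited and not induced. On mechanism the alternative avoids basic peroxide chemistry but its key step would itself be new chemistry.

Alternative 3: The cut is the C4–C5 bond, taken back as C4=C5. The acyclic mixed peroxyketal tert-butyl{[(3R)-3-{[3-methoxy-8-(trimethylsilyl)oct-1-en-7-yn-3-yl]peroxy}pent-4-en-1-yl]oxy}diphenylsilane A6 would be closed by a second-generation Grubbs catalyst, with loss of ethylene. The product would be tert-butyl{2-[(3R)-6-methoxy-6-[5-(trimethylsilyl)pent-4-yn-1-yl]-3,6-dihydro-1,2-dioxin-3-yl]ethoxy}diphenylsilane A7 as both C6 epimers. The descriptor at C3 is R only because the ring alkene carbon outranks the arm; the spatial arrangement is that of the target.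
- In its favour: the ring closure is an irreversible C–C bond formation that does not depend on a ketal equilibrium and does not touch O–O or C3, and both epimers of A6 can cyclise. On kinetic security of the ring closure it is equal or better.
- Against it: the allylic hydroperoxide half of A6 needs the same kind of SN2 as the chosen plan, now on an allylic sulfonate where SN2′ attack and ionisation threaten regio- and stereochemical integrity. The ketal-bearing vinyl group sits on a quaternary carbon and would engage the catalyst slowly. The silyl alkyne invites enyne metathesis.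
- Product stability and reduction: A7 has an allylic C3–H next to the peroxide and is open to Kornblum–DeLaMare rearrangement by base or by ruthenium residues. C4=C5 must then be reduced by diimide without touching O–O or the alkyne.
- Comparison: on C6 the plans are equal, because the same acid/methanol equilibration would follow the reduction. On C3 the alternative is no easier. On step economy it is worse, because of the extra reduction and the two vinyl fragments, whereas the chosen plan delivers C4–C5 saturated.

Key step: step 10

Remark on the chemistry: 6 is taken as a catalogue ketone; 13 is not an article of commerce, so it is made in step 8 and handled only in solution.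

## Route

Step 1
Reactants: 1 2-[(4S)-2,2-dimethyl-1,3-dioxolan-4-yl]ethan-1-ol
Product: 2 tert-butyl{2-[(4S)-2,2-dimethyl-1,3-dioxolan-4-yl]ethoxy}diphenylsilane
Conditions: TBDPSCl (1.1 equiv), imidazole (2.2 equiv), CH2Cl2, 0 °C → rt
Reagents that add atoms: tert-butyl(chloro)diphenylsilane, CC(C)(C)[Si](Cl)(c1ccccc1)c1ccccc1
Why: Imidazole-promoted silylation of the primary alcohol; TBDPS is chosen because it has to outlast aqueous acetic acid, LiN(i-Pr)2, the cesium peroxide and the sulfonic acid of the key step and still leave with fluoride.

Step 2
Reactants: 2 tert-butyl{2-[(4S)-2,2-dimethyl-1,3-dioxolan-4-yl]ethoxy}diphenylsilane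
Product: 3 (2S)-4-[(tert-butyldiphenylsilyl)oxy]butane-1,2-diol
Conditions: AcOH–H2O (4:1), 40 °C
Reagents that add atoms: none
Why: Acid hydrolysis of the isopropylidene acetal; the primary TBDPS ether tolerates aqueous acetic acid and the stereocentre is not involved.

Step 3
Reactants: 3 (2S)-4-[(tert-butyldiphenylsilyl)oxy]butane-1,2-diol
Product: 5 tert-butyl{2-[(2S)-oxiran-2-yl]ethoxy}diphenylsilane, via monotosylate 4 (not isolated)
Conditions: NaH (2.2 equiv), 1-tosylimidazole (1.05 equiv), THF, 0 °C → rt
Reagents that add atoms: none
Why: One-pot sulfonylation of the less hindered primary alkoxide followed by intramolecular Williamson closure (3-exo-tet) by the secondary alkoxide; no bond to the stereocentre is broken, so it stays (S).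

Step 4
Reactants: 6 hept-6-yn-2-one
Product: 7 2-(hept-6-yn-2-ylidene)-1,1-dimethylhydrazine
Conditions: Me2NNH2 (3 equiv), AcOH (cat.), EtOH, reflux
Reagents that add atoms: 1,1-dimethylhydrazine, CN(C)N
Why: Condensation of a methyl ketone to its N,N-dimethylhydrazone, which masks the carbonyl and makes the α-methyl group cleanly metalatable.

Step 5
Reactants: 7 2-(hept-6-yn-2-ylidene)-1,1-dimethylhydrazine; 5 tert-butyl{2-[(2S)-oxiran-2-yl]ethoxy}diphenylsilane
Product: 9 (9R)-11-[(tert-butyldiphenylsilyl)oxy]-9-hydroxyundec-1-yn-6-one, via hydroxy hydrazone 8 (not isolated)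
Conditions: 7 (1.2 equiv), LiN(i-Pr)2 (2.5 equiv), THF, −78 → 0 °C; then 5, 0 °C → rt; then sat. aq. oxalic acid, Et2O, rt
Reagents that add atoms: water, O
Why: Corey–Enders azaenolate alkylation: the first equivalent of base removes the alkyne proton, the second metalates the methyl side of the hydrazone, and the azaenolate carbon (far more reactive towards an epoxide in THF than a lithium acetylide) opens 5 at its CH2 terminus by SN2; biphasic oxalic acid then hydrolyses the hydrazone. The C–O bond of the stereocentre is untouched, so the carbinol is (R): same spatial arrangement as in 5, the descriptor changes only because the priorities change.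

Step 6
Reactants: 9 (9R)-11-[(tert-butyldiphenylsilyl)oxy]-9-hydroxyundec-1-yn-6-one
Product: 10 (3R)-1-[(tert-butyldiphenylsilyl)oxy]-6-oxoundec-10-yn-3-yl methanesulfonate
Conditions: MsCl (1.3 equiv), Et3N (2 equiv), CH2Cl2, −10 → 0 °C
Reagents that add atoms: methanesulfonyl chloride, CS(=O)(=O)Cl
Why: O-sulfonylation of the secondary alcohol with retention (only the O–S bond forms); triethylamine at low temperature is too weak a base for enolate chemistry of the γ-sulfonyloxy ketone, which is used without delay.

Step 7
Reactants: 10 (3R)-1-[(tert-butyldiphenylsilyl)oxy]-6-oxoundec-10-yn-3-yl methanesulfonate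
Product: 11 (3R)-1-[(tert-butyldiphenylsilyl)oxy]-6,6-dimethoxyundec-10-yn-3-yl methanesulfonate
Conditions: HC(OMe)3 (3 equiv), PPTS (0.1 equiv), MeOH, rt; Et3N quench
Reagents that add atoms: trimethyl orthoformate, COC(OC)OC; methanol, CO
Why: Acid-catalysed ketalization with the orthoester as water scavenger; the ketone has to be masked because under the base of step 9 a free γ-mesyloxy ketone would close to a cyclopropyl ketone through its enolate and would add the peroxide anion. The ketal can only be made after sulfonylation, since a free γ-hydroxyl would give the cyclic methyl ketal.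

Step 8
Reactants: 12 2,3-dimethylbut-2-ene
Product: 13 2-hydroperoxy-2-methoxypropane
Conditions: O3, MeOH–CH2Cl2, −78 °C; N2 purge; kept as a stock solution
Reagents that add atoms: ozone, [O-][O+]=O; methanol, CO
Why: Ozonolysis in methanol (Criegee mechanism): the primary ozonide fragments to acetone and acetone O-oxide, which methanol traps as the α-methoxy hydroperoxide, a monoprotected hydrogen peroxide whose cap falls off in mild acid.

Step 9
Reactants: 11 (3R)-1-[(tert-butyldiphenylsilyl)oxy]-6,6-dimethoxyundec-10-yn-3-yl methanesulfonate; 13 2-hydroperoxy-2-methoxypropane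
Product: 14 tert-butyl({(3S)-6,6-dimethoxy-3-[(2-methoxypropan-2-yl)peroxy]undec-10-yn-1-yl}oxy)diphenylsilane
Conditions: 13 (3 equiv), CsOH·H2O (2 equiv), DMF, 0 °C → rt
Reagents that add atoms: none
Why: SN2 displacement of a secondary methanesulfonate by the cesium salt of a monoprotected hydroperoxide, a known route to secondary peroxides, with inversion: (R)-mesylate to (S)-peroxide, the C3 configuration of the target. Keeping 13 in excess over CsOH leaves the weakly basic, strongly nucleophilic peroxide anion as the only base, which limits E2 and spares the silyl ether, the ketal and the alkyne C–H.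

Step 10
Reactants: 14 tert-butyl({(3S)-6,6-dimethoxy-3-[(2-methoxypropan-2-yl)peroxy]undec-10-yn-1-yl}oxy)diphenylsilane
Product: 17 tert-butyl{2-[(3S,6R)-6-methoxy-6-(pent-4-yn-1-yl)-1,2-dioxan-3-yl]ethoxy}diphenylsilane, via hydroperoxy ketone 15 (not isolated), via peroxyhemiketal 16 (not isolated)
Conditions: camphorsulfonic acid (CSA, 0.1 equiv), THF, H2O (5 equiv), 0 °C → rt; then MeOH (to 0.02 M), rt, 16–24 h; Et3N quench
Reagents that add atoms: methanol, CO
Why: Acid-catalysed peroxyketalization of a γ-hydroperoxy ketone, the known entry to 3-alkoxy-1,2-dioxanes. In wet THF the acid hydrolyses the 2-methoxypropan-2-yl peroxyketal and the dimethyl ketal of 14 to 15, whose hydroperoxide oxygen adds reversibly to the C6 carbonyl (6-exo-trig, forming O1–C6) to give 16. In methanol, protonation and loss of water from 16 give a ring peroxycarbenium ion at C6 that methanol captures, forming C6–OMe. Both events are reversible, so the C6 epimers interconvert through that ion and the mixture should drain to the chair with the methoxy group axial (anomeric stabilisation by O1) and the pentynyl chain and the C3 arm both equatorial, which is the (3S,6R) isomer. The new stereocentre C6 is therefore set by thermodynamic control under the influence of C3, and C3 has no adjacent carbonyl or leaving group and cannot epimerise. The step needs the six-membered peroxyketal to win over the acyclic dimethyl ketal and over the C6 epimer; intramolecularity and the large excess of methanol secure the first, the anomeric and equatorial preferences the second. The primary TBDPS ether and the alkyne should survive catalytic sulfonic acid at room temperature, and keeping the arm silylated stops its hydroxyl from bridging to C6.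

Step 11
Reactants: 17 tert-butyl{2-[(3S,6R)-6-methoxy-6-(pent-4-yn-1-yl)-1,2-dioxan-3-yl]ethoxy}diphenylsilane
Product: 18 2-[(3S,6R)-6-methoxy-6-(pent-4-yn-1-yl)-1,2-dioxan-3-yl]ethan-1-ol
Conditions: Bu4NF (1.5 equiv), THF, 0 °C → rt; aq. NH4Cl
Reagents that add atoms: none
Why: Fluoride cleavage of the silyl ether; dialkyl peroxides and peroxyketals tolerate fluoride, and since no carbonyl is yet β to the peroxide oxygen, base-induced β-elimination has no handle.

Step 12
Reactants: 18 2-[(3S,6R)-6-methoxy-6-(pent-4-yn-1-yl)-1,2-dioxan-3-yl]ethan-1-ol
Product: 20 2-[(3S,6R)-6-methoxy-6-(pent-4-yn-1-yl)-1,2-dioxan-3-yl]acetic acid, via aldehyde 19 (not isolated)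
Conditions: TEMPO (0.2 equiv), PhI(OAc)2 (2.5 equiv), MeCN–H2O (1:1), 0 °C → rt; aq. Na2S2O3
Reagents that add atoms: water, O
Why: Oxoammonium (TEMPO) oxidation with PhI(OAc)2 as terminal oxidant in aqueous acetonitrile takes the alcohol to the aldehyde and its hydrate on to the acid. The medium is weakly acidic, non-basic and non-reducing, so the O–O bond, the peroxyketal and the alkyne should be inert and the β-peroxy aldehyde 19 never meets a base.

Step 13
Reactants: 21 dec-9-en-1-ol
Product: 22 dec-9-enal
Conditions: TEMPO (0.1 equiv), PhI(OAc)2 (1.1 equiv), CH2Cl2, rt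
Reagents that add atoms: none
Why: Oxoammonium-catalysed oxidation of a primary alcohol stops at the aldehyde in anhydrous CH2Cl2; the terminal alkene is inert.

Step 14
Reactants: 22 dec-9-enal
Product: 23 (1E)-1-iodoundeca-1,10-diene
Conditions: CrCl2 (6 equiv), CHI3 (2 equiv), 1,4-dioxane–THF (6:1), 0 °C → rt
Reagents that add atoms: iodoform, IC(I)I
Why: Takai olefination: CrCl2 reduces iodoform to a geminal dichromium carbenoid that adds to the aldehyde and eliminates from the less hindered arrangement to give the (E)-iodoalkene. The dioxane-rich solvent is chosen to raise the E preference, and the remote alkene does not react.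

Step 15
Reactants: 20 2-[(3S,6R)-6-methoxy-6-(pent-4-yn-1-yl)-1,2-dioxan-3-yl]acetic acid; 23 (1E)-1-iodoundeca-1,10-diene
Product: 24 2-[(3S,6R)-6-[(6E)-hexadeca-6,15-dien-4-yn-1-yl]-6-methoxy-1,2-dioxan-3-yl]acetic acid
Conditions: Pd(PPh3)4 (5 mol %), CuI (10 mol %), Et3N (5 equiv), THF, rt, degassed; work-up at pH 4
Reagents that add atoms: none
Why: Sonogashira coupling: oxidative addition of zerovalent palladium to the C–I bond with retention of the E geometry, transmetalation of the copper acetylide, reductive elimination to the enyne. The acid is carried as its triethylammonium salt, and an alkenyl iodide couples at room temperature, which keeps the contact of the O–O bond with catalytic phosphine and low-valent metal short.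

## Compound list

1 | 2-[(4S)-2,2-dimethyl-1,3-dioxolan-4-yl]ethan-1-ol | CC1(C)OC[C@H](CCO)O1 | starting material
2 | tert-butyl{2-[(4S)-2,2-dimethyl-1,3-dioxolan-4-yl]ethoxy}diphenylsilane | CC1(C)OC[C@H](CCO[Si](c2ccccc2)(c2ccccc2)C(C)(C)C)O1 | intermediate
3 | (2S)-4-[(tert-butyldiphenylsilyl)oxy]butane-1,2-diol | OC[C@@H](O)CCO[Si](c1ccccc1)(c1ccccc1)C(C)(C)C | intermediate
4 | (2S)-4-[(tert-butyldiphenylsilyl)oxy]-2-hydroxybutyl 4-methylbenzenesulfonate | Cc1ccc(cc1)S(=O)(=O)OC[C@@H](O)CCO[Si](c1ccccc1)(c1ccccc1)C(C)(C)C | intermediate
5 | tert-butyl{2-[(2S)-oxiran-2-yl]ethoxy}diphenylsilane | C1[C@H](CCO[Si](c2ccccc2)(c2ccccc2)C(C)(C)C)O1 | intermediate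
6 | hept-6-yn-2-one | CC(=O)CCCC#C | starting material
7 | 2-(hept-6-yn-2-ylidene)-1,1-dimethylhydrazine | CC(CCCC#C)=NN(C)C | intermediate
8 | (3R)-1-[(tert-butyldiphenylsilyl)oxy]-6-(2,2-dimethylhydrazinylidene)undec-10-yn-3-ol | C#CCCCC(=NN(C)C)CC[C@@H](O)CCO[Si](c1ccccc1)(c1ccccc1)C(C)(C)C | intermediate
9 | (9R)-11-[(tert-butyldiphenylsilyl)oxy]-9-hydroxyundec-1-yn-6-one | C#CCCCC(=O)CC[C@@H](O)CCO[Si](c1ccccc1)(c1ccccc1)C(C)(C)C | intermediate
10 | (3R)-1-[(tert-butyldiphenylsilyl)oxy]-6-oxoundec-10-yn-3-yl methanesulfonate | C#CCCCC(=O)CC[C@@H](OS(C)(=O)=O)CCO[Si](c1ccccc1)(c1ccccc1)C(C)(C)C | intermediate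
11 | (3R)-1-[(tert-butyldiphenylsilyl)oxy]-6,6-dimethoxyundec-10-yn-3-yl methanesulfonate | C#CCCCC(OC)(OC)CC[C@@H](OS(C)(=O)=O)CCO[Si](c1ccccc1)(c1ccccc1)C(C)(C)C | intermediate
12 | 2,3-dimethylbut-2-ene | CC(C)=C(C)C | starting material
13 | 2-hydroperoxy-2-methoxypropane | COC(C)(C)OO | intermediate
14 | tert-butyl({(3S)-6,6-dimethoxy-3-[(2-methoxypropan-2-yl)peroxy]undec-10-yn-1-yl}oxy)diphenylsilane | C#CCCCC(OC)(OC)CC[C@H](OOC(C)(C)OC)CCO[Si](c1ccccc1)(c1ccccc1)C(C)(C)C | intermediate
15 | (9S)-11-[(tert-butyldiphenylsilyl)oxy]-9-hydroperoxyundec-1-yn-6-one | C#CCCCC(=O)CC[C@H](OO)CCO[Si](c1ccccc1)(c1ccccc1)C(C)(C)C | intermediate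
16 | (6S)-6-{2-[(tert-butyldiphenylsilyl)oxy]ethyl}-3-(pent-4-yn-1-yl)-1,2-dioxan-3-ol (both C3 epimers; ring tautomer of 15) | C#CCCCC1(O)CC[C@@H](CCO[Si](c2ccccc2)(c2ccccc2)C(C)(C)C)OO1 | intermediate
17 | tert-butyl{2-[(3S,6R)-6-methoxy-6-(pent-4-yn-1-yl)-1,2-dioxan-3-yl]ethoxy}diphenylsilane | C#CCCC[C@]1(OC)CC[C@@H](CCO[Si](c2ccccc2)(c2ccccc2)C(C)(C)C)OO1 | intermediate
18 | 2-[(3S,6R)-6-methoxy-6-(pent-4-yn-1-yl)-1,2-dioxan-3-yl]ethan-1-ol | C#CCCC[C@]1(OC)CC[C@@H](CCO)OO1 | intermediate
19 | 2-[(3S,6R)-6-methoxy-6-(pent-4-yn-1-yl)-1,2-dioxan-3-yl]acetaldehyde | C#CCCC[C@]1(OC)CC[C@@H](CC=O)OO1 | intermediate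
20 | 2-[(3S,6R)-6-methoxy-6-(pent-4-yn-1-yl)-1,2-dioxan-3-yl]acetic acid | C#CCCC[C@]1(OC)CC[C@@H](CC(=O)O)OO1 | intermediate
21 | dec-9-en-1-ol | C=CCCCCCCCCO | starting material
22 | dec-9-enal | C=CCCCCCCCC=O | intermediate
23 | (1E)-1-iodoundeca-1,10-diene | C=CCCCCCCC/C=C/I | intermediate
24 | 2-[(3S,6R)-6-[(6E)-hexadeca-6,15-dien-4-yn-1-yl]-6-methoxy-1,2-dioxan-3-yl]acetic acid | C=CCCCCCCC/C=C/C#CCCC[C@]1(OC)CC[C@@H](CC(=O)O)OO1 | target

## Step count and least certain steps

Total: 15 steps. Longest linear sequence: 11 steps from 1 (steps 1, 2, 3, 5, 6, 7, 9, 10, 11, 12, 15). Steps 4, 8, 13 and 14 are side branches. All peroxides, and 13 in particular, are to be handled in solution behind a shield.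

Step 10 (key step). The equilibration at C6 may stop short of the thermodynamic distribution. Prolonged protic acid may also start to remove the silyl ether, after which the freed hydroxyl would bridge to C6, or may start Hock-type cleavage of the peroxyketal. The fallback replaces protic equilibration by a low-temperature substitution on the preformed ring. It sets out from 14: the sequence is stopped after the aqueous stage and the ring tautomer 16 is isolated. 16 is then treated with MeOSiMe3 and catalytic Me3SiOTf in CH2Cl2 at −78 °C. The hemiketal oxygen is silylated and leaves, and the ring peroxycarbenium ion is captured along the axial trajectory, which leads to the same axial-methoxy isomer. The route is rejoined at 17. No compound outside the list is made (F0).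

Step 9. E2 elimination, or participation of a ketal oxygen at the sulfonate-bearing carbon, may outrun the intermolecular SN2 on a hindered secondary centre, with loss of material and of stereochemical integrity. The fallback makes the C–O bond intramolecularly and sets out from 11. Urea–hydrogen peroxide and catalytic Sc(OTf)3 in methanol exchange one methoxy group of the ketal for a hydroperoxy group to give (3R)-1-[(tert-butyldiphenylsilyl)oxy]-6-hydroperoxy-6-methoxyundec-10-yn-3-yl methanesulfonate F1. KOt-Bu with 18-crown-6 in THF then closes the ring by 6-exo-tet attack of the peroxide anion on the sulfonate carbon with inversion. This gives tert-butyl{2-[(3S)-6-methoxy-6-(pent-4-yn-1-yl)-1,2-dioxan-3-yl]ethoxy}diphenylsilane F2 as both C6 epimers. Camphorsulfonic acid in methanol equilibrates F2, and the route is rejoined at 17. This is the one contingency in which O1–C6 is formed before O2–C3 and the ring is not closed by the key step; it bypasses 15, while the thermodynamic control of C6 is kept.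

Step 7. During ketalization the hemiketal or ketal oxygen may attack the sulfonate-bearing carbon (5-exo-tet), which would close a tetrahydrofuran and destroy the leaving group. The fallback removes the leaving group from the acidic step and sets out from 9. Ac2O, pyridine and catalytic DMAP give (3R)-1-[(tert-butyldiphenylsilyl)oxy]-6-oxoundec-10-yn-3-yl acetate F3. HC(OMe)3 and PPTS in methanol give (3R)-1-[(tert-butyldiphenylsilyl)oxy]-6,6-dimethoxyundec-10-yn-3-yl acetate F4. K2CO3 in methanol gives (3R)-1-[(tert-butyldiphenylsilyl)oxy]-6,6-dimethoxyundec-10-yn-3-ol F5, which is kept basic. MsCl and Et3N then return to the route at 11.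

Step 5. The two carbanionic sites of the dianion may compete (alkylation at the acetylide), or the aggregated dianion may open the epoxide sluggishly. The fallback caps the alkyne so that only one anion is present, and sets out from 5. The Grignard reagent from (5-chloropent-1-yn-1-yl)trimethylsilane and Mg in THF is acylated with N-methoxy-N-methylacetamide to 7-(trimethylsilyl)hept-6-yn-2-one F6. Me2NNH2 gives 1,1-dimethyl-2-[7-(trimethylsilyl)hept-6-yn-2-ylidene]hydrazine F7. One equivalent of LiN(i-Pr)2 followed by 5 gives (3R)-1-[(tert-butyldiphenylsilyl)oxy]-6-(2,2-dimethylhydrazinylidene)-11-(trimethylsilyl)undec-10-yn-3-ol F8. Oxalic acid hydrolysis gives (9R)-11-[(tert-butyldiphenylsilyl)oxy]-9-hydroxy-1-(trimethylsilyl)undec-1-yn-6-one F9. K2CO3 in methanol removes the silyl cap and the route is rejoined at 9.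

Step 14. Incomplete E selectivity in the olefination would carry a Z isomer into the final coupling, where it is hard to remove. The fallback builds the iodoalkene by syn hydrometalation and sets out from 22. Dimethyl (1-diazo-2-oxopropyl)phosphonate and K2CO3 in methanol (Ohira–Bestmann) give undec-10-en-1-yne F10. One equivalent of Cp2Zr(H)Cl, which reacts faster with the terminal alkyne than with the terminal alkene, gives chloridobis(cyclopentadienyl)[(1E)-undeca-1,10-dien-1-yl]zirconium F11. Iodine then cleaves the C–Zr bond with retention and the route is rejoined at 23.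

Step 15. The carboxylate may sequester the copper and slow acetylide formation. A slow coupling would lengthen the exposure of the O–O bond to phosphine and low-valent metal and favour alkyne homocoupling. The fallback couples before the oxidation and sets out from 18. Coupling with 23 under the same catalyst gives 2-[(3S,6R)-6-[(6E)-hexadeca-6,15-dien-4-yn-1-yl]-6-methoxy-1,2-dioxan-3-yl]ethan-1-ol F12. TEMPO and PhI(OAc)2 in aqueous acetonitrile oxidise it through 2-[(3S,6R)-6-[(6E)-hexadeca-6,15-dien-4-yn-1-yl]-6-methoxy-1,2-dioxan-3-yl]acetaldehyde F13, and the route is rejoined at 24.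

## Further compounds

F0 | step 10 | none | none
F1 | step 9 | (3R)-1-[(tert-butyldiphenylsilyl)oxy]-6-hydroperoxy-6-methoxyundec-10-yn-3-yl methanesulfonate (both C6 epimers) | C#CCCCC(OC)(OO)CC[C@@H](OS(C)(=O)=O)CCO[Si](c1ccccc1)(c1ccccc1)C(C)(C)C
F2 | step 9 | tert-butyl{2-[(3S)-6-methoxy-6-(pent-4-yn-1-yl)-1,2-dioxan-3-yl]ethoxy}diphenylsilane (both C6 epimers) | C#CCCCC1(OC)CC[C@@H](CCO[Si](c2ccccc2)(c2ccccc2)C(C)(C)C)OO1
F3 | step 7 | (3R)-1-[(tert-butyldiphenylsilyl)oxy]-6-oxoundec-10-yn-3-yl acetate | C#CCCCC(=O)CC[C@@H](OC(C)=O)CCO[Si](c1ccccc1)(c1ccccc1)C(C)(C)C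
F4 | step 7 | (3R)-1-[(tert-butyldiphenylsilyl)oxy]-6,6-dimethoxyundec-10-yn-3-yl acetate | C#CCCCC(OC)(OC)CC[C@@H](OC(C)=O)CCO[Si](c1ccccc1)(c1ccccc1)C(C)(C)C
F5 | step 7 | (3R)-1-[(tert-butyldiphenylsilyl)oxy]-6,6-dimethoxyundec-10-yn-3-ol | C#CCCCC(OC)(OC)CC[C@@H](O)CCO[Si](c1ccccc1)(c1ccccc1)C(C)(C)C
F6 | step 5 | 7-(trimethylsilyl)hept-6-yn-2-one | CC(=O)CCCC#C[Si](C)(C)C
F7 | step 5 | 1,1-dimethyl-2-[7-(trimethylsilyl)hept-6-yn-2-ylidene]hydrazine | CC(CCCC#C[Si](C)(C)C)=NN(C)C
F8 | step 5 | (3R)-1-[(tert-butyldiphenylsilyl)oxy]-6-(2,2-dimethylhydrazinylidene)-11-(trimethylsilyl)undec-10-yn-3-ol | C[Si](C)(C)C#CCCCC(=NN(C)C)CC[C@@H](O)CCO[Si](c1ccccc1)(c1ccccc1)C(C)(C)C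
F9 | step 5 | (9R)-11-[(tert-butyldiphenylsilyl)oxy]-9-hydroxy-1-(trimethylsilyl)undec-1-yn-6-one | C[Si](C)(C)C#CCCCC(=O)CC[C@@H](O)CCO[Si](c1ccccc1)(c1ccccc1)C(C)(C)C
F10 | step 14 | undec-10-en-1-yne | C=CCCCCCCCC#C
F11 | step 14 | chloridobis(cyclopentadienyl)[(1E)-undeca-1,10-dien-1-yl]zirconium | C=CCCCCCCC/C=C/[Zr+2]Cl.c1cc[cH-]c1.c1cc[cH-]c1
F12 | step 15 | 2-[(3S,6R)-6-[(6E)-hexadeca-6,15-dien-4-yn-1-yl]-6-methoxy-1,2-dioxan-3-yl]ethan-1-ol | C=CCCCCCCC/C=C/C#CCCC[C@]1(OC)CC[C@@H](CCO)OO1
F13 | step 15 | 2-[(3S,6R)-6-[(6E)-hexadeca-6,15-dien-4-yn-1-yl]-6-methoxy-1,2-dioxan-3-yl]acetaldehyde | C=CCCCCCCC/C=C/C#CCCC[C@]1(OC)CC[C@@H](CC=O)OO1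
A1 | alternative 1 | (2R)-2-{[(tert-butyldimethylsilyl)oxy]methyl}-7-[5-(triisopropylsilyl)pent-4-yn-1-yl]-2,3-dihydrooxepine | CC(C)[Si](C(C)C)(C(C)C)C#CCCCC1=CC=CC[C@H](CO[Si](C)(C)C(C)(C)C)O1
A2 | alternative 1 | (1R,3R,5R)-3-{[(tert-butyldimethylsilyl)oxy]methyl}-1-[5-(triisopropylsilyl)pent-4-yn-1-yl]-2,6,7-trioxabicyclo[3.2.2]non-8-ene | CC(C)[Si](C(C)C)(C(C)C)C#CCCC[C@@]12C=C[C@@H](C[C@H](CO[Si](C)(C)C(C)(C)C)O1)OO2
A3 | alternative 2 | methyl 3-methoxy-3-[(triethylsilyl)peroxy]propanoate | COC(=O)CC(OC)OO[Si](CC)(CC)CC
A4 | alternative 2 | [5-(1-methoxycyclopropyl)pent-1-yn-1-yl]trimethylsilane | COC1(CCCC#C[Si](C)(C)C)CC1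
A5 | alternative 2 | methyl 2-[(3S)-6-methoxy-6-[5-(trimethylsilyl)pent-4-yn-1-yl]-1,2-dioxan-3-yl]acetate (both C6 epimers) | C[Si](C)(C)C#CCCCC1(OC)CC[C@@H](CC(=O)OC)OO1
A6 | alternative 3 | tert-butyl{[(3R)-3-{[3-methoxy-8-(trimethylsilyl)oct-1-en-7-yn-3-yl]peroxy}pent-4-en-1-yl]oxy}diphenylsilane (both epimers at the ketal carbon) | C[Si](C)(C)C#CCCCC(OC)(C=C)OO[C@@H](C=C)CCO[Si](c1ccccc1)(c1ccccc1)C(C)(C)C
A7 | alternative 3 | tert-butyl{2-[(3R)-6-methoxy-6-[5-(trimethylsilyl)pent-4-yn-1-yl]-3,6-dihydro-1,2-dioxin-3-yl]ethoxy}diphenylsilane (both C6 epimers) | C[Si](C)(C)C#CCCCC1(OC)C=C[C@@H](CCO[Si](c2ccccc2)(c2ccccc2)C(C)(C)C)OO1
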